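The target's cis-fused cyclohexane/oxepinone core hides a γ,δ-unsaturated carboxyl array: lactone carbonyl C1, ring-fusion carbons C9a and C5a, and the C5=C4 alkene of the seven-membered ring (2-benzoxepine numbering). It is unlocked by an Ireland–Claisen ring contraction of a ten-membered (E)-allylic lactone, which closes the cyclohexane by the C9a–C5a bond and sets the all-cis C6/C5a/C9a triad in one step; the precursor is a 7-isopropyl-4-methylene oxecin-2-one. Alkylation/ring-closing metathesis then builds the oxepinone. The same contraction in the antipodal series, followed by decarboxylative epoxide opening, gives the side-chain acid, which opens the spiro-epoxide of the core.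

Key step: step 7

Remark: by CIP analysis of the target SMILES the two carbocycles belong to antipodal series (core 5aR,6R,9S,9aS; side-chain ring 1R,6S), so steps 2 and 11 use the two enantiomers of one catalyst. Compounds 1, 2, 4, 6, 15 and 28 are taken as commercially available.

Step 1
Reactants: 1 (E)-4-methylpent-2-en-1-ol; 2 diethyl chlorophosphate
Product: 3 diethyl (E)-4-methylpent-2-en-1-yl phosphate
Conditions: Et3N, DMAP (cat.), CH2Cl2, 0 °C to rt
Reagents that add atoms: none
Why: O-phosphorylation of the primary allylic alcohol should give the leaving group for the copper-catalysed SN2′ substitution; no stereocentre is involved and the E-olefin is untouched.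

Step 2
Reactants: 3 diethyl (E)-4-methylpent-2-en-1-yl phosphate; 4 (E)-3-(tert-butyldimethylsilyloxy)prop-1-enylboronic acid pinacol ester
Product: 5 (S,E)-tert-butyl[(4-isopropylhexa-2,5-dien-1-yl)oxy]dimethylsilane
Conditions: CuCl (5 mol %), chiral sulfonate-bearing imidazolinium salt (NHC precursor, 5.5 mol %), NaOMe, THF, 22 °C
Reagents that add atoms: none
Why: copper-catalysed enantioselective allylic substitution with an alkenylboron reagent: methoxide-promoted boron-to-copper transfer gives an NHC–copper alkenyl that attacks the γ-carbon (SN2′), the chiral carbene choosing the olefin face and so setting C4 as S, with the alkenyl E geometry retained.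

Step 3
Reactants: 5 (S,E)-tert-butyl[(4-isopropylhexa-2,5-dien-1-yl)oxy]dimethylsilane; 6 3-bromobut-3-en-1-ol
Product: 8 (6R,7E)-9-[(tert-butyldimethylsilyl)oxy]-6-isopropyl-3-methylenenon-7-en-1-ol, via B-alkyl-9-BBN adduct 7 (not isolated)
Conditions: 9-BBN-H, THF, 0 °C to rt; then 6, PdCl2(dppf), AsPh3, Cs2CO3, DMF/THF/H2O, rt
Reagents that add atoms: none
Why: 9-BBN should hydroborate only the monosubstituted olefin (anti-Markovnikov), and B-alkyl Suzuki–Miyaura coupling with the 2-bromoalkene then installs the 1,1-disubstituted olefin; the internal E-olefin and the stereocentre are not touched.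

Step 4
Reactants: 8 (6R,7E)-9-[(tert-butyldimethylsilyl)oxy]-6-isopropyl-3-methylenenon-7-en-1-ol
Product: 9 (6R,7E)-9-[(tert-butyldimethylsilyl)oxy]-6-isopropyl-3-methylenenon-7-enoic acid
Conditions: TEMPO (20 mol %), PhI(OAc)2 (2.2 equiv), MeCN/H2O (1:1), rt
Reagents that add atoms: water, O
Why: oxoammonium-mediated oxidation of the primary alcohol through the aldehyde hydrate to the acid runs near neutrality, which should keep the 3-methylene unit out of conjugation and leave the silyl ether and olefins intact.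

Step 5
Reactants: 9 (6R,7E)-9-[(tert-butyldimethylsilyl)oxy]-6-isopropyl-3-methylenenon-7-enoic acid
Product: 10 (6R,7E)-9-hydroxy-6-isopropyl-3-methylenenon-7-enoic acid
Conditions: HF·pyridine, THF/pyridine, 0 °C to rt
Reagents that add atoms: none
Why: fluoride-driven cleavage of the primary silyl ether under non-basic conditions should free the allylic alcohol without isomerising the β,γ-unsaturated acid.

Step 6
Reactants: 10 (6R,7E)-9-hydroxy-6-isopropyl-3-methylenenon-7-enoic acid
Product: 11 (7R,8E)-7-isopropyl-4-methylene-3,4,5,6,7,10-hexahydro-2H-oxecin-2-one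
Conditions: PPh3, DIAD, toluene/THF, slow addition of 10 (final 1 mM), 0 °C to rt
Reagents that add atoms: none
Why: Mitsunobu macrolactonisation activates the primary allylic alcohol, not the acid, so the carboxylate should close the ten-membered ring by SN2 without ketene formation or conjugation of the 3-methylene acid; the E-olefin is retained and three sp2 centres relieve transannular strain.

Step 7
Reactants: 11 (7R,8E)-7-isopropyl-4-methylene-3,4,5,6,7,10-hexahydro-2H-oxecin-2-one
Product: 14 (1S,2S,3R)-3-isopropyl-6-methylene-2-vinylcyclohexane-1-carboxylic acid, via silyl ketene acetal 12 (not isolated), via trimethylsilyl ester 13 (not isolated)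
Conditions: LiN(iPr)2, Me3SiCl/Et3N (premixed), THF, −78 °C; then toluene, 80 °C; then 1 M HCl, THF, rt
Reagents that add atoms: none
Why: the amide base removes the doubly activated C3–H of 11 and the extended enolate is O-silylated in situ; kinetic enolisation and the ten-membered ring both place C4 cis to the ring oxygen in ketene acetal 12. On warming, 12 should undergo the [3,3]-sigmatropic Ireland–Claisen shift, the closest known type being the ring contraction of macrocyclic lactone silyl ketene acetals to 2-alkenylcycloalkanecarboxylic acids. The new C1–C2 bond of 14 (later C9a–C5a) closes the cyclohexane transannularly, a four-atom ring contraction through a chair-like pericyclic array fused to a chair-like incipient carbocycle as in a cis-decalin. The ring-cis ketene acetal and the E-olefin force the carboxyl carbon equatorial and the vinyl carbon axial on the new ring, so C1 and C2 emerge cis; the existing C7 centre of 11 keeps its isopropyl group equatorial, which selects the olefin face and should give the all-cis (1S,2S,3R) triad. The step needs O- over C-silylation and α- over γ-reaction of the dienolate, secured by the in situ silyl chloride quench at −78 °C, and face selectivity, secured by the equatorial preference of isopropyl.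

Step 8
Reactants: 14 (1S,2S,3R)-3-isopropyl-6-methylene-2-vinylcyclohexane-1-carboxylic acid; 15 tert-butyl 2-(bromomethyl)acrylate
Product: 16 2-(tert-butoxycarbonyl)allyl (1S,2S,3R)-3-isopropyl-6-methylene-2-vinylcyclohexane-1-carboxylate
Conditions: KHCO3, DMF, 0 °C to rt
Reagents that add atoms: none
Why: carboxylate O-alkylation by the activated allylic bromide (SN2 and SN2′ give the same ester) under a weak base should not epimerise C1 or move the exocyclic olefin into conjugation.

Step 9
Reactants: 16 2-(tert-butoxycarbonyl)allyl (1S,2S,3R)-3-isopropyl-6-methylene-2-vinylcyclohexane-1-carboxylate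
Product: 17 tert-butyl (5aR,6R,9aS)-6-isopropyl-9-methylene-1-oxo-1,3,5a,6,7,8,9,9a-octahydro-2-benzoxepine-4-carboxylate
Conditions: second-generation Hoveyda–Grubbs catalyst RuCl2(H2IMes)(=CH-C6H4-2-OiPr) (10 mol %), 1,4-benzoquinone (10 mol %), toluene (2 mM), 80 °C
Reagents that add atoms: none
Why: ring-closing metathesis of the vinyl group with the 2-substituted acrylate should close the seven-membered lactone because the two arms are cis on the cyclohexane; the ring fixes the C4=C5 geometry (ester trans to C5a), and the exocyclic methylene could only give a cyclobutene and stays out.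

Step 10
Reactants: 17 tert-butyl (5aR,6R,9aS)-6-isopropyl-9-methylene-1-oxo-1,3,5a,6,7,8,9,9a-octahydro-2-benzoxepine-4-carboxylate
Product: 18 tert-butyl (5aR,6R,9S,9aS)-6-isopropyl-1-oxo-3,5a,6,7,8,9a-hexahydro-1H-spiro[2-benzoxepine-9,2'-oxirane]-4-carboxylate
Conditions: mCPBA, NaHCO3, CH2Cl2, 0 °C
Reagents that add atoms: 3-chloroperoxybenzoic acid (mCPBA), O=C(OO)c1cccc(Cl)c1
Why: Prilezhaev epoxidation should take only the electron-rich 1,1-disubstituted olefin (the enoate is inert), the peracid approaching from the face opposite the axial C5a–C5 bond and the adjacent C9a–C1 bond (equatorial attack), which places the oxygen trans to C1 and sets C9 as S.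

Step 11
Reactants: 3 diethyl (E)-4-methylpent-2-en-1-yl phosphate; 4 (E)-3-(tert-butyldimethylsilyloxy)prop-1-enylboronic acid pinacol ester
Product: 19 (R,E)-tert-butyl[(4-isopropylhexa-2,5-dien-1-yl)oxy]dimethylsilane
Conditions: CuCl (5 mol %), enantiomeric imidazolinium salt (NHC precursor, 5.5 mol %), NaOMe, THF, 22 °C
Reagents that add atoms: none
Why: the same copper-catalysed enantioselective SN2′ allylic substitution as in step 2, with the mirror-image carbene ligand, should set C4 as R.

Step 12
Reactants: 19 (R,E)-tert-butyl[(4-isopropylhexa-2,5-dien-1-yl)oxy]dimethylsilane; 6 3-bromobut-3-en-1-ol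
Product: 21 (6S,7E)-9-[(tert-butyldimethylsilyl)oxy]-6-isopropyl-3-methylenenon-7-en-1-ol, via B-alkyl-9-BBN adduct 20 (not isolated)
Conditions: 9-BBN-H, THF, 0 °C to rt; then 6, PdCl2(dppf), AsPh3, Cs2CO3, DMF/THF/H2O, rt
Reagents that add atoms: none
Why: chemoselective hydroboration of the terminal olefin and B-alkyl Suzuki–Miyaura coupling, as in step 3; the stereocentre is not touched.

Step 13
Reactants: 21 (6S,7E)-9-[(tert-butyldimethylsilyl)oxy]-6-isopropyl-3-methylenenon-7-en-1-ol
Product: 22 (6S,7E)-9-[(tert-butyldimethylsilyl)oxy]-6-isopropyl-3-methylenenon-7-enoic acid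
Conditions: TEMPO (20 mol %), PhI(OAc)2 (2.2 equiv), MeCN/H2O (1:1), rt
Reagents that add atoms: water, O
Why: oxoammonium-mediated oxidation of the primary alcohol to the acid under near-neutral conditions, as in step 4.

Step 14
Reactants: 22 (6S,7E)-9-[(tert-butyldimethylsilyl)oxy]-6-isopropyl-3-methylenenon-7-enoic acid
Product: 23 (6S,7E)-9-hydroxy-6-isopropyl-3-methylenenon-7-enoic acid
Conditions: HF·pyridine, THF/pyridine, 0 °C to rt
Reagents that add atoms: none
Why: fluoride-driven desilylation of the primary allylic silyl ether, as in step 5.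

Step 15
Reactants: 23 (6S,7E)-9-hydroxy-6-isopropyl-3-methylenenon-7-enoic acid
Product: 24 (7S,8E)-7-isopropyl-4-methylene-3,4,5,6,7,10-hexahydro-2H-oxecin-2-one
Conditions: PPh3, DIAD, toluene/THF, slow addition of 23 (final 1 mM), 0 °C to rt
Reagents that add atoms: none
Why: Mitsunobu macrolactonisation through the activated primary allylic alcohol, as in step 6.

Step 16
Reactants: 24 (7S,8E)-7-isopropyl-4-methylene-3,4,5,6,7,10-hexahydro-2H-oxecin-2-one
Product: 27 (1R,2R,3S)-3-isopropyl-6-methylene-2-vinylcyclohexane-1-carboxylic acid, via silyl ketene acetal 25 (not isolated), via trimethylsilyl ester 26 (not isolated)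
Conditions: LiN(iPr)2, Me3SiCl/Et3N (premixed), THF, −78 °C; then toluene, 80 °C; then 1 M HCl, THF, rt
Reagents that add atoms: none
Why: the Ireland–Claisen ring contraction of step 7 in the mirror-image series; the chair–chair transition state with equatorial isopropyl should again give the all-cis triad, here (1R,2R,3S).

Step 17
Reactants: 27 (1R,2R,3S)-3-isopropyl-6-methylene-2-vinylcyclohexane-1-carboxylic acid; 28 methyl 2-(bromomethyl)acrylate
Product: 29 2-(methoxycarbonyl)allyl (1R,2R,3S)-3-isopropyl-6-methylene-2-vinylcyclohexane-1-carboxylate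
Conditions: KHCO3, DMF, 0 °C to rt
Reagents that add atoms: none
Why: carboxylate O-alkylation by the activated allylic bromide, as in step 8; here the ester is a temporary tether.

Step 18
Reactants: 29 2-(methoxycarbonyl)allyl (1R,2R,3S)-3-isopropyl-6-methylene-2-vinylcyclohexane-1-carboxylate
Product: 30 methyl (5aS,6S,9aR)-6-isopropyl-9-methylene-1-oxo-1,3,5a,6,7,8,9,9a-octahydro-2-benzoxepine-4-carboxylate
Conditions: second-generation Hoveyda–Grubbs catalyst RuCl2(H2IMes)(=CH-C6H4-2-OiPr) (10 mol %), 1,4-benzoquinone (10 mol %), toluene (2 mM), 80 °C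
Reagents that add atoms: none
Why: ring-closing metathesis as in step 9; closing through the lactone tether fixes the trisubstituted acrylate geometry that the side-chain acid needs (carboxyl trans to the ring carbon).

Step 19
Reactants: 30 methyl (5aS,6S,9aR)-6-isopropyl-9-methylene-1-oxo-1,3,5a,6,7,8,9,9a-octahydro-2-benzoxepine-4-carboxylate
Product: 31 methyl (5aS,6S,9R,9aR)-6-isopropyl-1-oxo-3,5a,6,7,8,9a-hexahydro-1H-spiro[2-benzoxepine-9,2'-oxirane]-4-carboxylate
Conditions: mCPBA, NaHCO3, CH2Cl2, 0 °C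
Reagents that add atoms: 3-chloroperoxybenzoic acid (mCPBA), O=C(OO)c1cccc(Cl)c1
Why: Prilezhaev epoxidation of the exocyclic olefin from the face opposite C1 and C5, as in step 10; the oxygen trans to the C1 carboxyl is the arrangement the next step needs.

Step 20
Reactants: 31 methyl (5aS,6S,9R,9aR)-6-isopropyl-1-oxo-3,5a,6,7,8,9a-hexahydro-1H-spiro[2-benzoxepine-9,2'-oxirane]-4-carboxylate
Product: 33 (E)-2-(hydroxymethyl)-3-[(1R,6S)-3-(hydroxymethyl)-6-isopropylcyclohex-2-en-1-yl]acrylic acid, via epoxy dicarboxylate 32 (not isolated)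
Conditions: LiOH, THF/H2O (3:1), 0 °C to rt, then 70 °C; then 1 M HCl to pH 3, 0 °C
Reagents that add atoms: lithium hydroxide, [Li+].[OH-]
Why: saponification of the lactone and the methyl ester at low temperature (before any E1cB epoxide opening) gives a β,γ-epoxy carboxylate, which on heating should undergo decarboxylative Grob-type fragmentation (C–CO2 bond anti to the epoxide C–O bond) to the ring olefin and its CH2OH; the former C9 and C9a centres become sp2, while C5a and C6 survive as C1 (R) and C6 (S).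

Step 21
Reactants: 18 tert-butyl (5aR,6R,9S,9aS)-6-isopropyl-1-oxo-3,5a,6,7,8,9a-hexahydro-1H-spiro[2-benzoxepine-9,2'-oxirane]-4-carboxylate; 33 (E)-2-(hydroxymethyl)-3-[(1R,6S)-3-(hydroxymethyl)-6-isopropylcyclohex-2-en-1-yl]acrylic acid
Product: 34 tert-butyl ester of the target
Conditions: Cs2CO3 (20 mol %), DMF, 70 °C
Reagents that add atoms: none
Why: carboxylate ring opening of the 2,2-disubstituted epoxide at its CH2 carbon (SN2) should give the primary ester and the tertiary alcohol directly; the C9–O bond is not broken so C9 stays S, the alcohol groups of 33 cannot compete with its carboxylate, and the primary oxygen is never free, which excludes translactonisation onto C1.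

Step 22
Reactants: 34 tert-butyl ester of the target
Product: 35 CNP0361406.12
Conditions: TFA/CH2Cl2 (1:4), 0 °C to rt; then NaHCO3, MeOH/H2O, 0 °C
Reagents that add atoms: none
Why: acidolysis of the tert-butyl ester (loss of isobutene through the tert-butyl cation) should leave the lactone, the acrylate ester and the alcohols intact, the C9 carbinol being deactivated towards ionisation by its acyl-bearing neighbours; the mild basic work-up cleaves any trifluoroacetates.

Compound list

1 | (E)-4-methylpent-2-en-1-ol | CC(C)/C=C/CO | starting material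
2 | diethyl chlorophosphate | CCOP(=O)(Cl)OCC | starting material
3 | diethyl (E)-4-methylpent-2-en-1-yl phosphate | CC(C)/C=C/COP(=O)(OCC)OCC | intermediate
4 | (E)-3-(tert-butyldimethylsilyloxy)prop-1-enylboronic acid pinacol ester | CC(C)(C)[Si](C)(C)OC/C=C/B1OC(C)(C)C(C)(C)O1 | starting material
5 | (S,E)-tert-butyl[(4-isopropylhexa-2,5-dien-1-yl)oxy]dimethylsilane | CC(C)[C@H](/C=C/CO[Si](C)(C)C(C)(C)C)C=C | intermediate
6 | 3-bromobut-3-en-1-ol | C=C(Br)CCO | starting material
7 | 9-[(3R,4E)-6-(tert-butyldimethylsilyloxy)-3-isopropylhex-4-en-1-yl]-9-borabicyclo[3.3.1]nonane (not isolated) | CC(C)[C@H](/C=C/CO[Si](C)(C)C(C)(C)C)CCB1C2CCCC1CCC2 | intermediate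
8 | (6R,7E)-9-[(tert-butyldimethylsilyl)oxy]-6-isopropyl-3-methylenenon-7-en-1-ol | CC(C)[C@H](/C=C/CO[Si](C)(C)C(C)(C)C)CCC(=C)CCO | intermediate
9 | (6R,7E)-9-[(tert-butyldimethylsilyl)oxy]-6-isopropyl-3-methylenenon-7-enoic acid | CC(C)[C@H](/C=C/CO[Si](C)(C)C(C)(C)C)CCC(=C)CC(=O)O | intermediate
10 | (6R,7E)-9-hydroxy-6-isopropyl-3-methylenenon-7-enoic acid | CC(C)[C@H](/C=C/CO)CCC(=C)CC(=O)O | intermediate
11 | (7R,8E)-7-isopropyl-4-methylene-3,4,5,6,7,10-hexahydro-2H-oxecin-2-one | CC(C)[C@H]1CCC(=C)CC(=O)OC/C=C/1 | intermediate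
12 | trimethylsilyl ketene acetal of 11, ring oxygen cis to C4 (not isolated) | CC(C)[C@H]1CCC(=C)/C=C(O[Si](C)(C)C)\OC/C=C/1 | intermediate
13 | trimethylsilyl (1S,2S,3R)-3-isopropyl-6-methylene-2-vinylcyclohexane-1-carboxylate (not isolated) | CC(C)[C@H]1CCC(=C)[C@@H](C(=O)O[Si](C)(C)C)[C@H]1C=C | intermediate
14 | (1S,2S,3R)-3-isopropyl-6-methylene-2-vinylcyclohexane-1-carboxylic acid | CC(C)[C@H]1CCC(=C)[C@@H](C(=O)O)[C@H]1C=C | intermediate
15 | tert-butyl 2-(bromomethyl)acrylate | C=C(CBr)C(=O)OC(C)(C)C | starting material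
16 | 2-(tert-butoxycarbonyl)allyl (1S,2S,3R)-3-isopropyl-6-methylene-2-vinylcyclohexane-1-carboxylate | CC(C)[C@H]1CCC(=C)[C@@H](C(=O)OCC(=C)C(=O)OC(C)(C)C)[C@H]1C=C | intermediate
17 | tert-butyl (5aR,6R,9aS)-6-isopropyl-9-methylene-1-oxo-1,3,5a,6,7,8,9,9a-octahydro-2-benzoxepine-4-carboxylate | CC(C)[C@H]1CCC(=C)[C@H]2C(=O)OCC(C(=O)OC(C)(C)C)=C[C@@H]12 | intermediate
18 | tert-butyl (5aR,6R,9S,9aS)-6-isopropyl-1-oxo-3,5a,6,7,8,9a-hexahydro-1H-spiro[2-benzoxepine-9,2'-oxirane]-4-carboxylate | CC(C)[C@H]1CC[C@@]2(CO2)[C@H]3C(=O)OCC(C(=O)OC(C)(C)C)=C[C@@H]13 | intermediate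
19 | (R,E)-tert-butyl[(4-isopropylhexa-2,5-dien-1-yl)oxy]dimethylsilane | CC(C)[C@@H](/C=C/CO[Si](C)(C)C(C)(C)C)C=C | intermediate
20 | 9-[(3S,4E)-6-(tert-butyldimethylsilyloxy)-3-isopropylhex-4-en-1-yl]-9-borabicyclo[3.3.1]nonane (not isolated) | CC(C)[C@@H](/C=C/CO[Si](C)(C)C(C)(C)C)CCB1C2CCCC1CCC2 | intermediate
21 | (6S,7E)-9-[(tert-butyldimethylsilyl)oxy]-6-isopropyl-3-methylenenon-7-en-1-ol | CC(C)[C@@H](/C=C/CO[Si](C)(C)C(C)(C)C)CCC(=C)CCO | intermediate
22 | (6S,7E)-9-[(tert-butyldimethylsilyl)oxy]-6-isopropyl-3-methylenenon-7-enoic acid | CC(C)[C@@H](/C=C/CO[Si](C)(C)C(C)(C)C)CCC(=C)CC(=O)O | intermediate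
23 | (6S,7E)-9-hydroxy-6-isopropyl-3-methylenenon-7-enoic acid | CC(C)[C@@H](/C=C/CO)CCC(=C)CC(=O)O | intermediate
24 | (7S,8E)-7-isopropyl-4-methylene-3,4,5,6,7,10-hexahydro-2H-oxecin-2-one | CC(C)[C@@H]1CCC(=C)CC(=O)OC/C=C/1 | intermediate
25 | trimethylsilyl ketene acetal of 24, ring oxygen cis to C4 (not isolated) | CC(C)[C@@H]1CCC(=C)/C=C(O[Si](C)(C)C)\OC/C=C/1 | intermediate
26 | trimethylsilyl (1R,2R,3S)-3-isopropyl-6-methylene-2-vinylcyclohexane-1-carboxylate (not isolated) | CC(C)[C@@H]1CCC(=C)[C@H](C(=O)O[Si](C)(C)C)[C@@H]1C=C | intermediate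
27 | (1R,2R,3S)-3-isopropyl-6-methylene-2-vinylcyclohexane-1-carboxylic acid | CC(C)[C@@H]1CCC(=C)[C@H](C(=O)O)[C@@H]1C=C | intermediate
28 | methyl 2-(bromomethyl)acrylate | C=C(CBr)C(=O)OC | starting material
29 | 2-(methoxycarbonyl)allyl (1R,2R,3S)-3-isopropyl-6-methylene-2-vinylcyclohexane-1-carboxylate | CC(C)[C@@H]1CCC(=C)[C@H](C(=O)OCC(=C)C(=O)OC)[C@@H]1C=C | intermediate
30 | methyl (5aS,6S,9aR)-6-isopropyl-9-methylene-1-oxo-1,3,5a,6,7,8,9,9a-octahydro-2-benzoxepine-4-carboxylate | CC(C)[C@@H]1CCC(=C)[C@@H]2C(=O)OCC(C(=O)OC)=C[C@H]12 | intermediate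
31 | methyl (5aS,6S,9R,9aR)-6-isopropyl-1-oxo-3,5a,6,7,8,9a-hexahydro-1H-spiro[2-benzoxepine-9,2'-oxirane]-4-carboxylate | CC(C)[C@@H]1CC[C@]2(CO2)[C@@H]3C(=O)OCC(C(=O)OC)=C[C@H]13 | intermediate
32 | (3R,4R,5S,6S)-5-[(E)-2-carboxy-3-hydroxyprop-1-en-1-yl]-6-isopropyl-1-oxaspiro[2.5]octane-4-carboxylic acid, present as its dilithium salt (not isolated) | CC(C)[C@@H]1CC[C@]2(CO2)[C@H](C(=O)O)[C@@H]1/C=C(\CO)C(=O)O | intermediate
33 | (E)-2-(hydroxymethyl)-3-[(1R,6S)-3-(hydroxymethyl)-6-isopropylcyclohex-2-en-1-yl]acrylic acid | OC(=O)/C(CO)=C/[C@H]1C=C(CO)CC[C@H]1C(C)C | intermediate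
34 | tert-butyl (5aR,6R,9S,9aS)-9-hydroxy-9-[({(E)-2-(hydroxymethyl)-3-[(1R,6S)-3-(hydroxymethyl)-6-isopropylcyclohex-2-en-1-yl]acryloyl}oxy)methyl]-6-isopropyl-1-oxo-1,3,5a,6,7,8,9,9a-octahydro-2-benzoxepine-4-carboxylate | CC(C)[C@H]1CC[C@@](O)(COC(=O)/C(=C/[C@H]2C=C(CO)CC[C@H]2C(C)C)CO)[C@H]2C(=O)OCC(C(=O)OC(C)(C)C)=C[C@@H]12 | intermediate
35 | CNP0361406.12, (5aR,6R,9S,9aS)-9-hydroxy-9-[({(E)-2-(hydroxymethyl)-3-[(1R,6S)-3-(hydroxymethyl)-6-isopropylcyclohex-2-en-1-yl]acryloyl}oxy)methyl]-6-isopropyl-1-oxo-1,3,5a,6,7,8,9,9a-octahydro-2-benzoxepine-4-carboxylic acid | CC(C)[C@H]1CC[C@@](O)(COC(=O)/C(=C/[C@H]2C=C(CO)CC[C@H]2C(C)C)CO)[C@H]2C(=O)OCC(C(=O)O)=C[C@@H]12 | target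

Total step count: 22.
Longest linear sequence: 13 steps (step 1, steps 11 to 20, steps 21 and 22).

Steps most likely to fail

Step 7. The two chair-like transition states that differ in the olefin face may not be separated well enough, or part of the lactone enolate may be silylated with the other ketene acetal geometry, so that epimers at C1/C2 of 14 form. The fallback adds a second control element, 1,3-chirality transfer from a stereogenic carbinol carbon that is later lost as propene. It sets out from 3. Hydroboration of commercial (R)-tert-butyl(but-3-yn-2-yloxy)dimethylsilane with pinacolborane (Cp2Zr(H)Cl cat.) gives the (R,E)-alkenylboronate F1, which is used in place of 4 under the conditions of step 2 to give tert-butyl{[(2R,3E,5S)-5-isopropylhepta-3,6-dien-2-yl]oxy}dimethylsilane F2. Hydroboration with 9-BBN-H gives the B-alkyl adduct F3, which is coupled with 6 as in step 3 to the alcohol F4. Oxidation as in step 4 gives the acid F5 and HF·pyridine the hydroxy acid F6. Mitsunobu lactonisation, with inversion at the carbinol carbon, gives the (7R,8E,10S)-10-methyl lactone F7. Enolisation and silylation as in step 7 give the ketene acetal F8, whose chair transition state must now also keep the C10 methyl group equatorial; this is possible only for the olefin face that the equatorial isopropyl group already prefers (matched pair). Rearrangement gives the silyl ester F9 and, after hydrolysis, the (1S,2S,3R)-2-[(E)-prop-1-enyl] acid F10. Alkylation with 15 as in step 8 gives the ester F11, and ring-closing metathesis as in step 9 returns to the route at 17.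

Step 6. Oligomerisation may outrun closure of the ten-membered ring, or the carboxylate may attack in the SN2′ sense to give an eight-membered vinyl lactone. The fallback makes the ester bond first, between two molecules, and closes the ring by C–C coupling. It sets out from 5. Bu4NF in THF removes the silyl group to give (S,E)-4-isopropylhexa-2,5-dien-1-ol F12. Jones oxidation (CrO3, H2SO4, acetone) of 6 gives 3-bromobut-3-enoic acid F13. Esterification with DCC and catalytic DMAP at 0 °C gives the ester F14. 9-BBN-H should add only to the terminal vinyl group to give the B-alkyl adduct F15, which is added slowly to PdCl2(dppf), AsPh3 and Cs2CO3 in DMF/THF/H2O. This intramolecular B-alkyl Suzuki–Miyaura coupling forms the C4–C5 bond of the ring and returns to the route at 11.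

Step 21. The carboxylate has to attack an axial, neopentyl-type CH2 past the axial C5 carbon; the opening may be so slow that carboxylate exchange at the activated allylic C3–O bond of the lactone, or decay of 33 on long heating, takes over. The fallback forms the C9 diol by osmylation and then acylates at oxygen, so no substitution at carbon is needed. It sets out from 17 and 33. Silylation of 33 (tert-butyldimethylsilyl chloride, imidazole, DMF) gives the tris-silyl compound F16, whose silyl ester is cleaved (K2CO3, MeOH/H2O) to the bis-silyl ether acid F17. Dihydroxylation of 17 from the face opposite C1 and C5 under anhydrous conditions (OsO4 cat., N-methylmorpholine N-oxide, PhB(OH)2, CH2Cl2) catches the diol as the cyclic phenylboronate F18, which cannot translactonise. Exchange with pinacol at 0 °C frees the diol F19, which must be acylated at once at the primary hydroxyl, before it can translactonise onto C1, with the mixed anhydride of F17 (2,4,6-trichlorobenzoyl chloride, Et3N; then DMAP, toluene, −20 °C) to give the protected ester F20. TFA/CH2Cl2/H2O then removes the tert-butyl ester and both silyl ethers and returns to the route at 35.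

Further compounds

F1 | step 7 | (R,E)-tert-butyldimethyl{[4-(4,4,5,5-tetramethyl-1,3,2-dioxaborolan-2-yl)but-3-en-2-yl]oxy}silane | C[C@@H](O[Si](C)(C)C(C)(C)C)/C=C/B1OC(C)(C)C(C)(C)O1
F2 | step 7 | tert-butyl{[(2R,3E,5S)-5-isopropylhepta-3,6-dien-2-yl]oxy}dimethylsilane | CC(C)[C@H](/C=C/[C@@H](C)O[Si](C)(C)C(C)(C)C)C=C
F3 | step 7 | B-alkyl-9-BBN adduct of F2 | CC(C)[C@H](/C=C/[C@@H](C)O[Si](C)(C)C(C)(C)C)CCB1C2CCCC1CCC2
F4 | step 7 | (6R,7E,9R)-9-[(tert-butyldimethylsilyl)oxy]-6-isopropyl-3-methylenedec-7-en-1-ol | CC(C)[C@H](/C=C/[C@@H](C)O[Si](C)(C)C(C)(C)C)CCC(=C)CCO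
F5 | step 7 | (6R,7E,9R)-9-[(tert-butyldimethylsilyl)oxy]-6-isopropyl-3-methylenedec-7-enoic acid | CC(C)[C@H](/C=C/[C@@H](C)O[Si](C)(C)C(C)(C)C)CCC(=C)CC(=O)O
F6 | step 7 | (6R,7E,9R)-9-hydroxy-6-isopropyl-3-methylenedec-7-enoic acid | CC(C)[C@H](/C=C/[C@@H](C)O)CCC(=C)CC(=O)O
F7 | step 7 | (7R,8E,10S)-7-isopropyl-10-methyl-4-methylene-3,4,5,6,7,10-hexahydro-2H-oxecin-2-one | CC(C)[C@H]1CCC(=C)CC(=O)O[C@@H](C)/C=C/1
F8 | step 7 | trimethylsilyl ketene acetal of F7, ring oxygen cis to C4 | CC(C)[C@H]1CCC(=C)/C=C(O[Si](C)(C)C)\O[C@@H](C)/C=C/1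
F9 | step 7 | trimethylsilyl (1S,2S,3R)-3-isopropyl-6-methylene-2-[(E)-prop-1-en-1-yl]cyclohexane-1-carboxylate | CC(C)[C@H]1CCC(=C)[C@@H](C(=O)O[Si](C)(C)C)[C@H]1/C=C/C
F10 | step 7 | (1S,2S,3R)-3-isopropyl-6-methylene-2-[(E)-prop-1-en-1-yl]cyclohexane-1-carboxylic acid | CC(C)[C@H]1CCC(=C)[C@@H](C(=O)O)[C@H]1/C=C/C
F11 | step 7 | 2-(tert-butoxycarbonyl)allyl (1S,2S,3R)-3-isopropyl-6-methylene-2-[(E)-prop-1-en-1-yl]cyclohexane-1-carboxylate | CC(C)[C@H]1CCC(=C)[C@@H](C(=O)OCC(=C)C(=O)OC(C)(C)C)[C@H]1/C=C/C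
F12 | step 6 | (S,E)-4-isopropylhexa-2,5-dien-1-ol | CC(C)[C@H](/C=C/CO)C=C
F13 | step 6 | 3-bromobut-3-enoic acid | C=C(Br)CC(=O)O
F14 | step 6 | (S,E)-4-isopropylhexa-2,5-dien-1-yl 3-bromobut-3-enoate | CC(C)[C@H](/C=C/COC(=O)CC(Br)=C)C=C
F15 | step 6 | B-alkyl-9-BBN adduct of F14 | CC(C)[C@H](/C=C/COC(=O)CC(Br)=C)CCB1C2CCCC1CCC2
F16 | step 21 | tert-butyldimethylsilyl (E)-2-[(tert-butyldimethylsilyloxy)methyl]-3-[(1R,6S)-3-[(tert-butyldimethylsilyloxy)methyl]-6-isopropylcyclohex-2-en-1-yl]acrylate | CC(C)(C)[Si](C)(C)OC(=O)/C(CO[Si](C)(C)C(C)(C)C)=C/[C@H]1C=C(CO[Si](C)(C)C(C)(C)C)CC[C@H]1C(C)C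
F17 | step 21 | (E)-2-[(tert-butyldimethylsilyloxy)methyl]-3-[(1R,6S)-3-[(tert-butyldimethylsilyloxy)methyl]-6-isopropylcyclohex-2-en-1-yl]acrylic acid | OC(=O)/C(CO[Si](C)(C)C(C)(C)C)=C/[C@H]1C=C(CO[Si](C)(C)C(C)(C)C)CC[C@H]1C(C)C
F18 | step 21 | cyclic phenylboronate of the (5aR,6R,9S,9aS)-9-hydroxy-9-(hydroxymethyl) lactone tert-butyl ester | CC(C)[C@H]1CC[C@@]2(COB(c4ccccc4)O2)[C@H]3C(=O)OCC(C(=O)OC(C)(C)C)=C[C@@H]13
F19 | step 21 | tert-butyl (5aR,6R,9S,9aS)-9-hydroxy-9-(hydroxymethyl)-6-isopropyl-1-oxo-1,3,5a,6,7,8,9,9a-octahydro-2-benzoxepine-4-carboxylate | CC(C)[C@H]1CC[C@@](O)(CO)[C@H]2C(=O)OCC(C(=O)OC(C)(C)C)=C[C@@H]12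
F20 | step 21 | bis(tert-butyldimethylsilyl) ether of 34 | CC(C)[C@H]1CC[C@@](O)(COC(=O)/C(=C/[C@H]2C=C(CO[Si](C)(C)C(C)(C)C)CC[C@H]2C(C)C)CO[Si](C)(C)C(C)(C)C)[C@H]2C(=O)OCC(C(=O)OC(C)(C)C)=C[C@@H]12
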